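**Plan**

- Numbering: ring A is O1, C2 (aryl), C3, C4, C5; C6 is the hydroxymethyl carbon on C3 and C7 the aryl carbinol carbon on C4. C6 and C7 are cis on ring A, so they can be tied together as a γ-lactone (C6 acyl on the C7 oxygen). That makes C3 an enolisable α-carbon, while the oxygen on C5 (O1) can hold C2 as a mixed aryl acetal.
- Retrosynthetic cuts, in order: the two benzyl ethers; C6 back to the lactone carbonyl; C2–C3 of ring A; the acetal bond C2–O1; the lactone acyl bond C6–O(C7); the aldol bond C4–C7.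
- Forward: the aldol joins C4–C7, acid closes the lactone, hydrolysis and borane reduction give the C5 alcohol, transacetalisation hangs C2 on O1, the C2–C3 closure builds ring A on the lactone, then LiAlH4 and hydrogenolysis.
- Stereochemistry: C7 and C4 come from the syn-aldol under (S)-4-benzyl-oxazolidinone control (syn adduct gives the trans lactone). C3 is fixed by the tether (cis ring fusion, hence 3,4-cis). C2 is fixed by the exo position of its aryl group (2,3-trans).

Key step: step 9

Remark: the target is taken exactly as drawn in the SMILES, i.e. (2S,3R,4R) in ring A with a (7S) carbinol in the numbering above (2,3-trans, 3,4-cis).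

**Route**

Step 1
Reactants: 1 vanillin
Product: 2 O-benzylvanillin (4-(benzyloxy)-3-methoxybenzaldehyde)
Conditions: BnBr, K2CO3, DMF, rt
Reagents that add atoms: benzyl bromide, BrCc1ccccc1
Why: Williamson ether synthesis on the phenoxide should give the benzyl ether, which is inert to every later step until the final hydrogenolysis.

Step 2
Reactants: 3 4-tert-butoxy-4-oxobutanoic acid; 4 (S)-4-benzyl-1,3-oxazolidin-2-one
Product: 6 tert-butyl 4-[(4S)-4-benzyl-2-oxo-1,3-oxazolidin-3-yl]-4-oxobutanoate, via mixed pivalic anhydride 5 (not isolated)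
Conditions: PivCl, Et3N, THF, −20 °C; then 4, LiCl, −20 °C → rt
Reagents that add atoms: none
Why: N-acylation of the oxazolidinone through a mixed anhydride should occur at the unhindered succinyl carbonyl and leave the tert-butyl ester untouched.

Step 3
Reactants: 6 tert-butyl 4-[(4S)-4-benzyl-2-oxo-1,3-oxazolidin-3-yl]-4-oxobutanoate; 2 O-benzylvanillin
Product: 9 syn-aldol adduct tert-butyl (3S,4S)-3-[(4S)-4-benzyl-2-oxo-1,3-oxazolidine-3-carbonyl]-4-[4-(benzyloxy)-3-methoxyphenyl]-4-hydroxybutanoate, via Z-dibutylboron enolate 7 (not isolated), via dibutylboron aldolate 8 (not isolated)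
Conditions: Bu2BOTf, iPr2NEt, CH2Cl2, 0 °C; then 2, −78 → 0 °C; pH 7 buffer, MeOH, 30% H2O2, 0 °C
Reagents that add atoms: none
Why: In this Evans syn-aldol reaction the Z-boron enolate of the imide should add through a Zimmerman–Traxler chair on the face away from the benzyl group of the auxiliary, which sets C4 and C7 together as the (3S,4S) syn pair.

Step 4
Reactants: 9 syn-aldol adduct
Product: 11 trans-lactone imide (4S)-4-benzyl-3-{(2S,3S)-2-[4-(benzyloxy)-3-methoxyphenyl]-5-oxooxolane-3-carbonyl}-1,3-oxazolidin-2-one, via hydroxy acid 10 (not isolated)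
Conditions: TFA, CH2Cl2, 0 °C → rt
Reagents that add atoms: none
Why: Acidolysis of the tert-butyl ester followed by lactonisation of the γ-hydroxy acid should turn the syn-aldol into the trans-4,5-disubstituted lactone, which is also the more stable isomer if the benzylic C7–O bond ionises reversibly.

Step 5
Reactants: 11 trans-lactone imide
Product: 12 (2S,3S)-2-[4-(benzyloxy)-3-methoxyphenyl]-5-oxooxolane-3-carboxylic acid
Conditions: LiOH·H2O, 30% H2O2, THF/H2O (3:1), 0 °C; aq. Na2SO3; 1 M HCl
Reagents that add atoms: hydrogen peroxide (as LiOOH), OO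
Why: LiOOH cleavage of the Evans imide should attack the exocyclic carbonyl selectively without epimerising C4, and any lactone opening by hydroxide is reversed on acidification because only the five-membered ring can re-form.

Step 6
Reactants: 12 lactone acid
Product: 13 (4R,5S)-5-[4-(benzyloxy)-3-methoxyphenyl]-4-(hydroxymethyl)oxolan-2-one
Conditions: BH3·SMe2, THF, 0 °C → rt; MeOH
Reagents that add atoms: none
Why: Borane reduces a carboxylic acid through its acyloxyborane much faster than it reduces a lactone, so the C5 alcohol should form with the lactone and both stereocentres intact.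

Step 7
Reactants: 2 O-benzylvanillin
Product: 14 O-benzylvanillin dimethyl acetal (1-(benzyloxy)-4-(dimethoxymethyl)-2-methoxybenzene)
Conditions: HC(OMe)3, p-TsOH·H2O (cat.), MeOH, rt; Et3N
Reagents that add atoms: trimethyl orthoformate, COC(OC)OC; methanol, CO
Why: Acid-catalysed acetalisation of an aromatic aldehyde is driven to completion by the orthoformate, which consumes the water formed.

Step 8
Reactants: 13 hydroxymethyl lactone; 14 O-benzylvanillin dimethyl acetal
Product: 15 mixed methyl acetal (4R,5S)-5-[4-(benzyloxy)-3-methoxyphenyl]-4-({[4-(benzyloxy)-3-methoxyphenyl](methoxy)methoxy}methyl)oxolan-2-one (both acetal epimers)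
Conditions: 14 (3 equiv), PPTS (cat.), 5 Å molecular sieves, CH2Cl2, rt; Et3N
Reagents that add atoms: none
Why: In this acid-catalysed transacetalisation the primary alcohol should exchange one methoxy group of 14, with excess 14 and uptake of methanol by the sieves holding the equilibrium at the mixed acetal, whose new centre is of no consequence.

Step 9
Reactants: 15 mixed methyl acetal
Product: 18 bicyclic lactone (3S,3aR,6S,6aS)-3,6-bis[4-(benzyloxy)-3-methoxyphenyl]tetrahydro-1H,3H-furo[3,4-c]furan-1-one (cis-fused; both aryl groups exo), via silyl ketene acetal 16 (not isolated), via oxocarbenium triflate 17 (not isolated)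
Conditions: TMSOTf (3 equiv), iPr2NEt (4 equiv), CH2Cl2, −78 → 0 °C; aq. NaHCO3
Reagents that add atoms: none
Why: TMSOTf with the amine silylates the lactone carbonyl and removes a C3 proton to give ketene acetal 16, a further equivalent of TMSOTf strips the methoxy group from the acetal as TMSOMe to leave the aryl-stabilised oxocarbenium ion 17 held to C4 through C5 and O1, and C3 then bonds to C2 with loss of the silyl group. The closest known reaction is the Mukaiyama-type addition of an in situ silyl ketene acetal to an acetal-derived oxocarbenium ion, run here inside one molecule as in Lewis acid-promoted vinyl acetal to tetrahydrofuran rearrangements. Ring A closes in a 5-(enol-exo)-endo mode, the C3=C6 enol bond lying outside the new ring and the C2=O1 bond inside it. C3 is controlled by the short tether from C4, which lets C2 reach only the face of the ketene acetal that carries C5, so the new ring must be cis-fused to the lactone; C2 is controlled by its aryl group settling on the outer (exo) face of the folded bicycle, away from the lactone and its silyloxy group, and both acetal epimers converge on the same E-oxocarbenium ion. The step needs ionisation by loss of methoxide and not of the tethered alkoxide, which the more accessible and more basic methoxy oxygen should secure, and it needs the exo aryl orientation, which is also the more stable one should the benzylic C–O bonds equilibrate under the Lewis acid.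

Step 10
Reactants: 18 bicyclic lactone
Product: 19 (S)-[4-(benzyloxy)-3-methoxyphenyl]{(3R,4R,5S)-5-[4-(benzyloxy)-3-methoxyphenyl]-4-(hydroxymethyl)oxolan-3-yl}methanol
Conditions: LiAlH4, THF, 0 °C; aq. KNaC4H4O6
Reagents that add atoms: none
Why: LiAlH4 reduction of a lactone cleaves the acyl C6–O bond only, so the C6 primary alcohol and the C7 carbinol should appear with C7–O and all four stereocentres unchanged.

Step 11
Reactants: 19 di-O-benzyl derivative of the target
Product: 20 target
Conditions: H2 (1 atm), 10% Pd/C, EtOAc, rt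
Reagents that add atoms: none
Why: Catalytic hydrogenolysis under neutral conditions cleaves aryl benzyl ethers much faster than the secondary benzylic C7–OH and C2–O1 bonds, so the reaction should be stopped as soon as both benzyl groups are gone.

**Compound list**

1 | vanillin | COc1cc(C=O)ccc1O | starting material
2 | O-benzylvanillin, 4-(benzyloxy)-3-methoxybenzaldehyde | COc1cc(C=O)ccc1OCc1ccccc1 | intermediate
3 | 4-tert-butoxy-4-oxobutanoic acid | CC(C)(C)OC(=O)CCC(=O)O | starting material
4 | (S)-4-benzyl-1,3-oxazolidin-2-one | O=C1N[C@@H](Cc2ccccc2)CO1 | starting material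
5 | mixed anhydride of 3 with pivalic acid | CC(C)(C)OC(=O)CCC(=O)OC(=O)C(C)(C)C | intermediate
6 | tert-butyl 4-[(4S)-4-benzyl-2-oxo-1,3-oxazolidin-3-yl]-4-oxobutanoate | CC(C)(C)OC(=O)CCC(=O)N1[C@@H](Cc2ccccc2)COC1=O | intermediate
7 | Z-dibutylboron enolate of 6 | CCCCB(CCCC)O/C(=C\CC(=O)OC(C)(C)C)N1[C@@H](Cc2ccccc2)COC1=O | intermediate
8 | dibutylboron aldolate of 9 | COc1cc([C@@H](OB(CCCC)CCCC)[C@H](CC(=O)OC(C)(C)C)C(=O)N2[C@@H](Cc3ccccc3)COC2=O)ccc1OCc1ccccc1 | intermediate
9 | tert-butyl (3S,4S)-3-[(4S)-4-benzyl-2-oxo-1,3-oxazolidine-3-carbonyl]-4-[4-(benzyloxy)-3-methoxyphenyl]-4-hydroxybutanoate (syn-aldol) | COc1cc([C@@H](O)[C@H](CC(=O)OC(C)(C)C)C(=O)N2[C@@H](Cc3ccccc3)COC2=O)ccc1OCc1ccccc1 | intermediate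
10 | (3S,4S)-3-[(4S)-4-benzyl-2-oxo-1,3-oxazolidine-3-carbonyl]-4-[4-(benzyloxy)-3-methoxyphenyl]-4-hydroxybutanoic acid | COc1cc([C@@H](O)[C@H](CC(=O)O)C(=O)N2[C@@H](Cc3ccccc3)COC2=O)ccc1OCc1ccccc1 | intermediate
11 | (4S)-4-benzyl-3-{(2S,3S)-2-[4-(benzyloxy)-3-methoxyphenyl]-5-oxooxolane-3-carbonyl}-1,3-oxazolidin-2-one (trans lactone) | COc1cc([C@H]2OC(=O)C[C@@H]2C(=O)N3[C@@H](Cc4ccccc4)COC3=O)ccc1OCc1ccccc1 | intermediate
12 | (2S,3S)-2-[4-(benzyloxy)-3-methoxyphenyl]-5-oxooxolane-3-carboxylic acid | COc1cc([C@H]2OC(=O)C[C@@H]2C(=O)O)ccc1OCc1ccccc1 | intermediate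
13 | (4R,5S)-5-[4-(benzyloxy)-3-methoxyphenyl]-4-(hydroxymethyl)oxolan-2-one | COc1cc([C@H]2OC(=O)C[C@@H]2CO)ccc1OCc1ccccc1 | intermediate
14 | 1-(benzyloxy)-4-(dimethoxymethyl)-2-methoxybenzene | COc1cc(C(OC)OC)ccc1OCc1ccccc1 | intermediate
15 | (4R,5S)-5-[4-(benzyloxy)-3-methoxyphenyl]-4-({[4-(benzyloxy)-3-methoxyphenyl](methoxy)methoxy}methyl)oxolan-2-one, acetal epimers | COc1cc([C@H]2OC(=O)C[C@@H]2COC(OC)c2ccc(OCc3ccccc3)c(OC)c2)ccc1OCc1ccccc1 | intermediate
16 | trimethylsilyl ketene acetal of 15 (5-silyloxy-2,3-dihydrofuran, C4 and C7 unchanged) | COc1cc([C@H]2OC(O[Si](C)(C)C)=C[C@@H]2COC(OC)c2ccc(OCc3ccccc3)c(OC)c2)ccc1OCc1ccccc1 | intermediate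
17 | oxocarbenium triflate formed from 16 by loss of methoxide | COc1cc([C@H]2OC(O[Si](C)(C)C)=C[C@@H]2C[O+]=Cc2ccc(OCc3ccccc3)c(OC)c2)ccc1OCc1ccccc1.[O-]S(=O)(=O)C(F)(F)F | intermediate
18 | (3S,3aR,6S,6aS)-3,6-bis[4-(benzyloxy)-3-methoxyphenyl]tetrahydro-1H,3H-furo[3,4-c]furan-1-one, cis-fused, both aryl groups exo | COc1cc([C@H]2OC(=O)[C@@H]3[C@@H](c4ccc(OCc5ccccc5)c(OC)c4)OC[C@H]23)ccc1OCc1ccccc1 | intermediate
19 | (S)-[4-(benzyloxy)-3-methoxyphenyl]{(3R,4R,5S)-5-[4-(benzyloxy)-3-methoxyphenyl]-4-(hydroxymethyl)oxolan-3-yl}methanol | COc1cc([C@@H](O)[C@H]2CO[C@H](c3ccc(OCc4ccccc4)c(OC)c3)[C@H]2CO)ccc1OCc1ccccc1 | intermediate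
20 | (S)-(4-hydroxy-3-methoxyphenyl)[(3R,4R,5S)-5-(4-hydroxy-3-methoxyphenyl)-4-(hydroxymethyl)oxolan-3-yl]methanol | COc1cc([C@@H](O)[C@H]2CO[C@H](c3ccc(O)c(OC)c3)[C@H]2CO)ccc1O | target

**Step count and risks**

Total step count: 11. Longest linear sequence: 9 steps (steps 2, 3, 4, 5, 6, 8, 9, 10, 11 from 3 and 4; the line from vanillin through steps 1, 3, 4, 5, 6, 8, 9, 10, 11 is equally long).

Steps most likely to fail:

1. Step 9. The acetal may ionise on the tethered oxygen and shed the aryl unit. Soft enolisation of the lactone may be too slow, so that the oxocarbenium ion is consumed between molecules. Facial control at C2 may be weak.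
   The fallback sets out from 13 and returns at 19. It forms C2–C3 by an intermolecular aldol and closes ring A at C2–O1 instead.
   - DBU (cat.) in THF should move the acyl group from the C7 oxygen to the C5 oxygen to give (4R)-4-{(S)-[4-(benzyloxy)-3-methoxyphenyl](hydroxy)methyl}oxolan-2-one F1.
   - TBSOTf and 2,6-lutidine give its C7 silyl ether F2.
   - The lithium enolate (LiN(iPr)2, THF, −78 °C) adds to aldehyde 2 anti to the C4 substituent. In this isomeric lactone that is the C3 configuration of the target. The product is the trans-aldol adduct F3, as carbinol epimers.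
   - LiAlH4 opens the lactone to the silyloxy triol F4.
   - CSA (cat.) in CH2Cl2 at 0 °C ionises the free benzylic C2 alcohol. The C5 hydroxyl closes ring A with the aryl group trans to the C6 hydroxymethyl group, giving the C7 silyl ether of 19, F5.
   - TBAF in THF then gives 19.

2. Step 8. The mixed acetal may scramble to the symmetrical dialkyl acetal, hydrolyse during isolation, or the acyl group of 13 may migrate to the primary oxygen under prolonged acid.
   The fallback sets out from 14 (with 13) and returns at 15. It replaces the acid equilibrium by an irreversible alkylation under basic conditions. Acetal 14 and acetyl chloride in CH2Cl2 at 0 °C give the α-chloro ether 1-(benzyloxy)-4-[chloro(methoxy)methyl]-2-methoxybenzene F6. It is added without isolation to 13 and iPr2NEt at −20 °C, in the way a chloromethyl ether installs a methoxymethyl group.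

3. Step 4. The electron-rich benzylic carbinol may ionise in TFA. This would lead to dehydration to the cinnamoyl imide or to ring alkylation by the tert-butyl cation instead of clean lactonisation.
   The fallback sets out from 4 and 2 and returns at 11. It carries the lactone carbonyl as a terminal alkene, so no acid is needed.
   - 4 is acylated with pent-4-enoyl chloride (n-BuLi, THF, −78 °C) to give (S)-4-benzyl-3-(pent-4-enoyl)-1,3-oxazolidin-2-one F7.
   - The same Evans syn-aldol with 2 (Bu2BOTf, iPr2NEt) gives the allyl-substituted syn-aldol adduct F8.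
   - Lemieux–Johnson cleavage (OsO4 cat., NaIO4, 2,6-lutidine, dioxane/H2O) gives an aldehyde that closes on the C7 hydroxyl to give the lactol F9.
   - PhI(OAc)2 with TEMPO (cat.) in CH2Cl2 oxidises the lactol to lactone imide 11.

Further compounds
F1 | step 9 | (4R)-4-{(S)-[4-(benzyloxy)-3-methoxyphenyl](hydroxy)methyl}oxolan-2-one | COc1cc([C@@H](O)[C@H]2COC(=O)C2)ccc1OCc1ccccc1
F2 | step 9 | (4R)-4-{(S)-[4-(benzyloxy)-3-methoxyphenyl][(tert-butyldimethylsilyl)oxy]methyl}oxolan-2-one | COc1cc([C@@H](O[Si](C)(C)C(C)(C)C)[C@H]2COC(=O)C2)ccc1OCc1ccccc1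
F3 | step 9 | (3S,4R)-3-{[4-(benzyloxy)-3-methoxyphenyl](hydroxy)methyl}-4-{(S)-[4-(benzyloxy)-3-methoxyphenyl][(tert-butyldimethylsilyl)oxy]methyl}oxolan-2-one, carbinol epimers | COc1cc([C@@H](O[Si](C)(C)C(C)(C)C)[C@H]2COC(=O)[C@@H]2C(O)c2ccc(OCc3ccccc3)c(OC)c2)ccc1OCc1ccccc1
F4 | step 9 | (2R,3R)-2-{[4-(benzyloxy)-3-methoxyphenyl](hydroxy)methyl}-3-{(S)-[4-(benzyloxy)-3-methoxyphenyl][(tert-butyldimethylsilyl)oxy]methyl}butane-1,4-diol, carbinol epimers | COc1cc([C@@H](O[Si](C)(C)C(C)(C)C)[C@@H](CO)[C@H](CO)C(O)c2ccc(OCc3ccccc3)c(OC)c2)ccc1OCc1ccccc1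
F5 | step 9 | C7 O-tert-butyldimethylsilyl ether of 19 | COc1cc([C@@H](O[Si](C)(C)C(C)(C)C)[C@H]2CO[C@H](c3ccc(OCc4ccccc4)c(OC)c3)[C@H]2CO)ccc1OCc1ccccc1
F6 | step 8 | 1-(benzyloxy)-4-[chloro(methoxy)methyl]-2-methoxybenzene | COc1cc(C(Cl)OC)ccc1OCc1ccccc1
F7 | step 4 | (S)-4-benzyl-3-(pent-4-enoyl)-1,3-oxazolidin-2-one | C=CCCC(=O)N1[C@@H](Cc2ccccc2)COC1=O
F8 | step 4 | (S)-4-benzyl-3-{(2S,3S)-2-allyl-3-[4-(benzyloxy)-3-methoxyphenyl]-3-hydroxypropanoyl}-1,3-oxazolidin-2-one | COc1cc([C@@H](O)[C@H](CC=C)C(=O)N2[C@@H](Cc3ccccc3)COC2=O)ccc1OCc1ccccc1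
F9 | step 4 | (4S)-4-benzyl-3-{(2S,3S)-2-[4-(benzyloxy)-3-methoxyphenyl]-5-hydroxyoxolane-3-carbonyl}-1,3-oxazolidin-2-one, lactol anomers | COc1cc([C@H]2OC(O)C[C@@H]2C(=O)N3[C@@H](Cc4ccccc4)COC3=O)ccc1OCc1ccccc1
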